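**Plan**

- Numbering (decalin as a 4,9-friedodrimane): ring A = C1, C2, C3 (C=O), C4 (CHMe), C5 (CMe), C10 (H); ring B = C5, C6, C7, C8 (CHMe), C9 (CMe, C11H2–O–coumarin), C10.
- Retrosynthesis: first C4–CH3 (alkylation next to a C4 ester handle that is excised last), then C4–C5 and C9–C10 together, which opens both rings to an acyclic (E,E)-dienyl β-keto ester. Further cuts: C3–C4 (Roskamp), C11–O (Mitsunobu), C8–CH3 (cross-coupling), C8–C9 (Claisen condensation), C6–C7 (Johnson–Claisen), C10–C1 (Grignard).
- Forward: the chain is built linearly (steps 1–6), the coumarin and the β-keto ester are attached (steps 7–9), ring B and then ring A close in one cationic cascade (step 10), and C4 is methylated and de-esterified (steps 11–12).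
- Enabling feature: C8, C9, C10, C5 and C4 are contiguous. Ring B is substituted like the head ring of a polyprenoid cyclization product (C9 with CH3/CH2OAr, angular C5 methyl trans to H-10), and the C3 carbonyl lies 1,5 to C5. A cation at C9 can therefore be relayed through a C5=C10 bond to an enol at C4.
- Stereochemistry: C8/C9 from anti addition of H+ and C10 across the (E)-C8=C9 alkene; C10/C5 from anti addition across the (E)-C5=C10 alkene in a chair–chair fold; absolute sense from a chiral proton donor; C4 by equilibration to the equatorial methyl.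

Key step: step 10

Assumption: the target is taken exactly as written, (4S,5R,8S,9S,10S), with the C8 methyl axial and trans to the C9 methyl. The ligand antipode in step 10 is the one whose acid complex protonates the face of C8 that leads to this enantiomer.

**Step 1**
Reactants: 1 methacrolein; 2 2-(1,3-dioxolan-2-yl)ethylmagnesium bromide
Product: 3 (±)-5-(1,3-dioxolan-2-yl)-2-methylpent-1-en-3-ol
Conditions: THF, −78 → 0 °C; aq NH4Cl
Reagents that add atoms: none
Why: Grignard 1,2-addition to the enal should give the 2-methylallylic secondary alcohol needed for the Claisen step, whose racemic carbinol centre is destroyed in step 2.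

**Step 2**
Reactants: 3 (±)-5-(1,3-dioxolan-2-yl)-2-methylpent-1-en-3-ol; 4 triethyl orthoacetate
Product: 6 ethyl (4E)-7-(1,3-dioxolan-2-yl)-4-methylhept-4-enoate, via mixed ketene acetal 5 (not isolated)
Conditions: MeC(OEt)3 (5 equiv), EtCO2H (5 mol %), 140 °C, EtOH distilled off
Reagents that add atoms: none
Why: the Johnson–Claisen rearrangement through a chair transition state with the side chain equatorial should form C6–C7 and set the (E)-C5=C10 trisubstituted alkene.

**Step 3**
Reactants: 6 ethyl (4E)-7-(1,3-dioxolan-2-yl)-4-methylhept-4-enoate; 7 tert-butyl propionate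
Product: 9 tert-butyl (6E)-9-(1,3-dioxolan-2-yl)-2,6-dimethyl-3-oxonon-6-enoate, via lithium enolate 8 (not isolated)
Conditions: 7 (2.5 equiv), LiN(i-Pr)2 (2.5 equiv), THF, −78 °C; then 6, −78 → −20 °C; aq NH4Cl
Reagents that add atoms: none
Why: crossed Claisen condensation of the slowly self-condensing tert-butyl ester enolate with the ethyl ester should install C8 (as ketone), C9 with its methyl and C11, the racemic C9 centre becoming sp2 in step 4.

**Step 4**
Reactants: 9 tert-butyl (6E)-9-(1,3-dioxolan-2-yl)-2,6-dimethyl-3-oxonon-6-enoate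
Product: 11 tert-butyl (2Z,6E)-9-(1,3-dioxolan-2-yl)-2,6-dimethyl-3-{[(trifluoromethyl)sulfonyl]oxy}nona-2,6-dienoate, via sodium enolate 10 (not isolated)
Conditions: NaH, Et2O, 0 °C; Tf2O, −78 → 0 °C
Reagents that add atoms: trifluoromethanesulfonic anhydride, O=S(=O)(OS(=O)(=O)C(F)(F)F)C(F)(F)F
Why: O-sulfonylation of the sodium-chelated (Z)-enolate of the β-keto ester should give the (Z)-enol triflate, which fixes the geometry of the future tetrasubstituted C8=C9 bond.

**Step 5**
Reactants: 11 tert-butyl (2Z,6E)-9-(1,3-dioxolan-2-yl)-2,6-dimethyl-3-{[(trifluoromethyl)sulfonyl]oxy}nona-2,6-dienoate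
Product: 12 tert-butyl (2E,6E)-9-(1,3-dioxolan-2-yl)-2,3,6-trimethylnona-2,6-dienoate
Conditions: MeMgBr (1.5 equiv), Fe(acac)3 (5 mol %), THF/NMP, −30 °C
Reagents that add atoms: methylmagnesium bromide, C[Mg]Br
Why: iron-catalysed Kumada-type cross-coupling of the enol triflate should proceed with retention, so that the new C8 methyl is cis to the ester and trans to the C9 methyl.

**Step 6**
Reactants: 12 tert-butyl (2E,6E)-9-(1,3-dioxolan-2-yl)-2,3,6-trimethylnona-2,6-dienoate
Product: 13 (2E,6E)-9-(1,3-dioxolan-2-yl)-2,3,6-trimethylnona-2,6-dien-1-ol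
Conditions: i-Bu2AlH (2.5 equiv), CH2Cl2, −78 → 0 °C; aq potassium sodium tartrate
Reagents that add atoms: none
Why: 1,2-reduction of the unsaturated ester by the aluminium hydride should give the allylic alcohol (C11) without touching the acetal or the alkenes.

**Step 7**
Reactants: 13 (2E,6E)-9-(1,3-dioxolan-2-yl)-2,3,6-trimethylnona-2,6-dien-1-ol; 14 isofraxidin (7-hydroxy-6,8-dimethoxy-2H-chromen-2-one)
Product: 15 7-{[(2E,6E)-9-(1,3-dioxolan-2-yl)-2,3,6-trimethylnona-2,6-dien-1-yl]oxy}-6,8-dimethoxy-2H-chromen-2-one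
Conditions: PPh3, DIAD, THF, 0 °C → rt
Reagents that add atoms: none
Why: Mitsunobu etherification of the primary allylic alcohol with the acidic coumarin phenol should form the C11–O bond by SN2 displacement without allylic transposition.

**Step 8**
Reactants: 15 7-{[(2E,6E)-9-(1,3-dioxolan-2-yl)-2,3,6-trimethylnona-2,6-dien-1-yl]oxy}-6,8-dimethoxy-2H-chromen-2-one
Product: 16 (4E,8E)-10-[(6,8-dimethoxy-2-oxo-2H-chromen-7-yl)oxy]-5,8,9-trimethyldeca-4,8-dienal
Conditions: 1 M HCl, THF, rt
Reagents that add atoms: water, O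
Why: acid-catalysed hydrolysis of the dioxolane should release the C3 aldehyde under conditions too mild to ionise the allylic aryl ether.

**Step 9**
Reactants: 16 (4E,8E)-10-[(6,8-dimethoxy-2-oxo-2H-chromen-7-yl)oxy]-5,8,9-trimethyldeca-4,8-dienal; 17 ethyl diazoacetate
Product: 18 ethyl (6E,10E)-12-[(6,8-dimethoxy-2-oxo-2H-chromen-7-yl)oxy]-7,10,11-trimethyl-3-oxododeca-6,10-dienoate
Conditions: SnCl2 (10 mol %), CH2Cl2, rt
Reagents that add atoms: none
Why: the Roskamp reaction (Lewis-acid-catalysed addition of the diazo ester to the aldehyde, 1,2-hydride shift and loss of N2) should give the β-keto ester (C3–C4 bond) under neutral conditions that the coumarin tolerates.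

**Step 10**
Reactants: 18 ethyl (6E,10E)-12-[(6,8-dimethoxy-2-oxo-2H-chromen-7-yl)oxy]-7,10,11-trimethyl-3-oxododeca-6,10-dienoate
Product: 19 ethyl (1S,4aS,5S,6S,8aR)-5-{[(6,8-dimethoxy-2-oxo-2H-chromen-7-yl)oxy]methyl}-5,6,8a-trimethyl-2-oxodecahydronaphthalene-1-carboxylate
Conditions: 2'-methoxy-1,1'-binaphthalen-2-ol·SnCl4 (2 equiv, enantiomer giving 19), CH2Cl2, −78 °C; aq NaHCO3
Reagents that add atoms: none
Why: Proposed new method: the chiral Lewis-acid-assisted Brønsted acid should transfer a proton to C8 of the tetrasubstituted C8=C9 bond while the C5=C10 π-bond attacks C9 from the opposite face and the enol carbon C4 of the β-keto ester captures the developing C5 cation, so that C9–C10 and C4–C5 form in one chair–chair cationic cascade. The closest known reaction types are the SnCl4-promoted, proton-initiated polyene cyclization terminated at carbon by a β-keto ester and the enantioselective protonative polyprenoid cyclization with binaphthol-derived acid·SnCl4 complexes; new here are the tetrasubstituted, CH2OAr-bearing initiating alkene and the combination of the two. Ring B closes 6-endo-trig at C10, and ring A closes by 6-(enol-endo) attack of C4 on the trigonal C5 cation, which is the C4–C5 bond. Anti addition of H and C10 across the (E)-C8=C9 bond fixes C8 and C9 (C8 methyl axial and trans to the C9 methyl, CH2OAr equatorial); anti addition of C9 and C4 across the (E)-C5=C10 bond fixes the trans ring fusion with the C5 methyl cis to the C9 methyl; the enantiotopic face of C8 is chosen by the chiral proton donor; C4 stays epimerizable with the ester equatorial. The step needs protonation at C8 and not at C9 (only this mode lets the flanking C5=C10 bond assist through a six-membered chair), C- over O-termination (for which SnCl4-bound β-keto esters are the established terminators), and survival of the allylic C11–O bond (helped by the low basicity of the coumarinyl ether oxygen at −78 °C).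

**Step 11**
Reactants: 19 ethyl (1S,4aS,5S,6S,8aR)-5-{[(6,8-dimethoxy-2-oxo-2H-chromen-7-yl)oxy]methyl}-5,6,8a-trimethyl-2-oxodecahydronaphthalene-1-carboxylate
Product: 20 ethyl (1S,4aS,5S,6S,8aR)-5-{[(6,8-dimethoxy-2-oxo-2H-chromen-7-yl)oxy]methyl}-1,5,6,8a-tetramethyl-2-oxodecahydronaphthalene-1-carboxylate
Conditions: K2CO3, MeI, acetone, 50 °C
Reagents that add atoms: iodomethane, CI
Why: C-alkylation of the β-keto ester enolate with MeI should place the methyl on C4 from the face anti to the axial C5 methyl, a stereocentre that is reset in step 12.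

**Step 12**
Reactants: 20 ethyl (1S,4aS,5S,6S,8aR)-5-{[(6,8-dimethoxy-2-oxo-2H-chromen-7-yl)oxy]methyl}-1,5,6,8a-tetramethyl-2-oxodecahydronaphthalene-1-carboxylate
Product: 21 7-{[(1S,2S,4aR,5S,8aS)-1,2,4a,5-tetramethyl-6-oxodecahydronaphthalen-1-yl]methoxy}-6,8-dimethoxy-2H-chromen-2-one
Conditions: LiCl, DMSO/H2O, 150 °C
Reagents that add atoms: none
Why: Krapcho dealkoxycarbonylation should remove the ester, and protonation of the resulting enolate under equilibrating conditions should leave the C4 methyl in the more stable equatorial position, cis to the C5 methyl, as in friedelin-type 3-ketones.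

**Compound list**

1 | methacrolein (2-methylprop-2-enal) | C=C(C)C=O | starting material
2 | 2-(1,3-dioxolan-2-yl)ethylmagnesium bromide | Br[Mg]CCC1OCCO1 | starting material
3 | (±)-5-(1,3-dioxolan-2-yl)-2-methylpent-1-en-3-ol | C=C(C)C(O)CCC1OCCO1 | intermediate
4 | triethyl orthoacetate | CC(OCC)(OCC)OCC | starting material
5 | mixed ketene acetal 2-{3-[(1-ethoxyethenyl)oxy]-4-methylpent-4-en-1-yl}-1,3-dioxolane | C=C(OCC)OC(CCC1OCCO1)C(C)=C | intermediate
6 | ethyl (4E)-7-(1,3-dioxolan-2-yl)-4-methylhept-4-enoate | CCOC(=O)CC/C(C)=C/CCC1OCCO1 | intermediate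
7 | tert-butyl propionate | CCC(=O)OC(C)(C)C | starting material
8 | lithium enolate of tert-butyl propionate | [Li+].CC=C([O-])OC(C)(C)C | intermediate
9 | tert-butyl (6E)-9-(1,3-dioxolan-2-yl)-2,6-dimethyl-3-oxonon-6-enoate | CC(C(=O)OC(C)(C)C)C(=O)CC/C(C)=C/CCC1OCCO1 | intermediate
10 | sodium (Z)-enolate of 9 | [Na+].C/C(C(=O)OC(C)(C)C)=C(/[O-])CC/C(C)=C/CCC1OCCO1 | intermediate
11 | tert-butyl (2Z,6E)-9-(1,3-dioxolan-2-yl)-2,6-dimethyl-3-{[(trifluoromethyl)sulfonyl]oxy}nona-2,6-dienoate | C/C(C(=O)OC(C)(C)C)=C(/OS(=O)(=O)C(F)(F)F)CC/C(C)=C/CCC1OCCO1 | intermediate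
12 | tert-butyl (2E,6E)-9-(1,3-dioxolan-2-yl)-2,3,6-trimethylnona-2,6-dienoate | C/C(C(=O)OC(C)(C)C)=C(/C)CC/C(C)=C/CCC1OCCO1 | intermediate
13 | (2E,6E)-9-(1,3-dioxolan-2-yl)-2,3,6-trimethylnona-2,6-dien-1-ol | C/C(CO)=C(/C)CC/C(C)=C/CCC1OCCO1 | intermediate
14 | isofraxidin (7-hydroxy-6,8-dimethoxy-2H-chromen-2-one) | COc1cc2ccc(=O)oc2c(OC)c1O | starting material
15 | 7-{[(2E,6E)-9-(1,3-dioxolan-2-yl)-2,3,6-trimethylnona-2,6-dien-1-yl]oxy}-6,8-dimethoxy-2H-chromen-2-one | COc1cc2ccc(=O)oc2c(OC)c1OC/C(C)=C(\C)CC/C(C)=C/CCC1OCCO1 | intermediate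
16 | (4E,8E)-10-[(6,8-dimethoxy-2-oxo-2H-chromen-7-yl)oxy]-5,8,9-trimethyldeca-4,8-dienal | COc1cc2ccc(=O)oc2c(OC)c1OC/C(C)=C(\C)CC/C(C)=C/CCC=O | intermediate
17 | ethyl diazoacetate | CCOC(=O)C=[N+]=[N-] | starting material
18 | ethyl (6E,10E)-12-[(6,8-dimethoxy-2-oxo-2H-chromen-7-yl)oxy]-7,10,11-trimethyl-3-oxododeca-6,10-dienoate | COc1cc2ccc(=O)oc2c(OC)c1OC/C(C)=C(\C)CC/C(C)=C/CCC(=O)CC(=O)OCC | intermediate
19 | ethyl (1S,4aS,5S,6S,8aR)-5-{[(6,8-dimethoxy-2-oxo-2H-chromen-7-yl)oxy]methyl}-5,6,8a-trimethyl-2-oxodecahydronaphthalene-1-carboxylate (trans-decalin, ester equatorial on C4) | COc1cc2ccc(=O)oc2c(OC)c1OC[C@]1(C)[C@H]2CCC(=O)[C@@H](C(=O)OCC)[C@]2(C)CC[C@@H]1C | intermediate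
20 | ethyl (1S,4aS,5S,6S,8aR)-5-{[(6,8-dimethoxy-2-oxo-2H-chromen-7-yl)oxy]methyl}-1,5,6,8a-tetramethyl-2-oxodecahydronaphthalene-1-carboxylate (C4 methyl axial, ester equatorial) | COc1cc2ccc(=O)oc2c(OC)c1OC[C@]1(C)[C@H]2CCC(=O)[C@@](C)(C(=O)OCC)[C@]2(C)CC[C@@H]1C | intermediate
21 | 7-{[(1S,2S,4aR,5S,8aS)-1,2,4a,5-tetramethyl-6-oxodecahydronaphthalen-1-yl]methoxy}-6,8-dimethoxy-2H-chromen-2-one (CNP0225022.2) | COc1cc2ccc(=O)oc2c(OC)c1OC[C@]1(C)[C@H]2CCC(=O)[C@@H](C)[C@]2(C)CC[C@@H]1C | target

**Step count and risks**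

Total step count: 12. Longest linear sequence: 12 steps (1 → 21).

Steps most likely to fail:

1. Step 10 (proposed new method). The proton may be delivered to C9 instead of C8, the allylic C11–O bond may ionise, a 1,2-hydride shift from C11 to the C9 cation may intervene, the ketone oxygen may capture the C5 cation, or achiral protonation by a tin–keto ester complex may erode the facial selectivity. The fallback uses known chemistry and secures the enantiomer by resolution. Setting out from 18, the cyclization is run with achiral SnCl4 (2 equiv, CH2Cl2, −78 → −20 °C), a known type of proton-initiated, β-keto-ester-terminated polyene cyclization. It should give the same diastereomer as a racemate, that is 19 together with its enantiomer ent-19 F1. Condensation of the mixture with (S)-1-phenylethylamine (cat. AcOH, toluene, 4 Å sieves) should give two diastereomeric enamino esters, the (S)-1-phenylethylamine enamine of 19 F2 and the (S)-1-phenylethylamine enamine of ent-19 F3, to be separated by chromatography or crystallization. Hydrolysis of F2 with 1 M HCl in THF returns enantiopure 19, where the route is rejoined.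

2. Step 4. Triflation may occur partly through a non-chelated enolate, so that geometric purity at the future C8=C9 bond is lost and carried through step 5 into the wrong C8/C9 relationship. The fallback takes the geometry from an anti-carbomagnesiation instead. Setting out from 6, reduction with i-Bu2AlH (CH2Cl2, −78 °C) should give the aldehyde (4E)-7-(1,3-dioxolan-2-yl)-4-methylhept-4-enal F4. Seyferth–Gilbert homologation with dimethyl (1-diazo-2-oxopropyl)phosphonate (K2CO3, MeOH) should give the terminal alkyne 2-[(3E)-4-methyloct-3-en-7-yn-1-yl]-1,3-dioxolane F5. Hydroxymethylation (n-BuLi, then (CH2O)n, THF) should give the propargylic alcohol (6E)-9-(1,3-dioxolan-2-yl)-6-methylnon-6-en-2-yn-1-ol F6. Copper-catalysed anti addition of MeMgBr (CuI 10 mol %, THF, reflux) with iodine quench should give the iodo allylic alcohol (2Z,6E)-9-(1,3-dioxolan-2-yl)-3-iodo-2,6-dimethylnona-2,6-dien-1-ol F7. Negishi methylation with retention (MeZnCl, Pd(PPh3)4, THF) rejoins the route at 13.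

3. Step 11. Alkylation at the neopentyl-type C4, flanked by the quaternary C5, may be slow and may go to oxygen instead of carbon. The fallback moves the methylation to the acyclic stage, where C4 is unhindered. Setting out from 18, K2CO3 and MeI in acetone should give the α-methyl β-keto ester ethyl (6E,10E)-12-[(6,8-dimethoxy-2-oxo-2H-chromen-7-yl)oxy]-2,7,10,11-tetramethyl-3-oxododeca-6,10-dienoate F8. Its cyclization under the conditions of step 10 (ligand of the required handedness), now terminated by the fully substituted enol carbon, would deliver 20 directly, where the route is rejoined.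

**Further compounds**

F1 | step 10 | ent-19, ethyl (1R,4aR,5R,6R,8aS)-5-{[(6,8-dimethoxy-2-oxo-2H-chromen-7-yl)oxy]methyl}-5,6,8a-trimethyl-2-oxodecahydronaphthalene-1-carboxylate | COc1cc2ccc(=O)oc2c(OC)c1OC[C@@]1(C)[C@@H]2CCC(=O)[C@H](C(=O)OCC)[C@@]2(C)CC[C@H]1C
F2 | step 10 | (S)-1-phenylethylamine enamine of 19, ethyl (4aS,5S,6S,8aR)-5-{[(6,8-dimethoxy-2-oxo-2H-chromen-7-yl)oxy]methyl}-5,6,8a-trimethyl-2-{[(1S)-1-phenylethyl]amino}-3,4,4a,5,6,7,8,8a-octahydronaphthalene-1-carboxylate | COc1cc2ccc(=O)oc2c(OC)c1OC[C@]1(C)[C@H]2CCC(N[C@@H](C)c3ccccc3)=C(C(=O)OCC)[C@]2(C)CC[C@@H]1C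
F3 | step 10 | (S)-1-phenylethylamine enamine of ent-19, the (4aR,5R,6R,8aS) diastereomer of F2 | COc1cc2ccc(=O)oc2c(OC)c1OC[C@@]1(C)[C@@H]2CCC(N[C@@H](C)c3ccccc3)=C(C(=O)OCC)[C@@]2(C)CC[C@H]1C
F4 | step 4 | (4E)-7-(1,3-dioxolan-2-yl)-4-methylhept-4-enal | O=CCC/C(C)=C/CCC1OCCO1
F5 | step 4 | 2-[(3E)-4-methyloct-3-en-7-yn-1-yl]-1,3-dioxolane | C#CCC/C(C)=C/CCC1OCCO1
F6 | step 4 | (6E)-9-(1,3-dioxolan-2-yl)-6-methylnon-6-en-2-yn-1-ol | OCC#CCC/C(C)=C/CCC1OCCO1
F7 | step 4 | (2Z,6E)-9-(1,3-dioxolan-2-yl)-3-iodo-2,6-dimethylnona-2,6-dien-1-ol | OC/C(C)=C(\I)CC/C(C)=C/CCC1OCCO1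
F8 | step 11 | ethyl (6E,10E)-12-[(6,8-dimethoxy-2-oxo-2H-chromen-7-yl)oxy]-2,7,10,11-tetramethyl-3-oxododeca-6,10-dienoate | COc1cc2ccc(=O)oc2c(OC)c1OC/C(C)=C(\C)CC/C(C)=C/CCC(=O)C(C)C(=O)OCC
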